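Ring A of the chroman-2-one is disconnected into a four-carbon vinylketene (C8a, C4a, C5, C6) and a two-carbon ynol ether (C8, C7). A single thermal cascade between a 3-benzyloxy-4-alkylcyclobut-2-enone and a triisopropylsiloxyalkyne should forge C8a–C8, C7–C6 and C8a–C4a and deliver the pentasubstituted phloroglucinol with its three oxygens differentiated. The step exploits the position of O on C8a between the carbon-substituted C8 and C4a: the ketene carbonyl becomes exactly this oxygen, free and next to the ester arm, so the lactone can close only there. The C4 stereocentre comes from desymmetrised 3-phenylglutaric anhydride and is a spectator; the acyl group travels as a silylated carbinol.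

Key step: step 9

Remark: the dihydroquinidine-derived catalyst of step 1 is assumed to deliver the (S)-hemiester 2; if the optical rotation of 2 shows the antipode, the dihydroquinine pseudoenantiomer (DHQ)2AQN is used with nothing else changed.
Remark: locants C2–C8a follow chroman-2-one numbering (ring A is the benzo ring); the carbinol carbon is deliberately racemic, so 23–25 are epimer pairs that converge at 26.

Step 1
Reactants: 1 3-phenylglutaric anhydride
Product: 2 (S)-5-methoxy-5-oxo-3-phenylpentanoic acid
Conditions: MeOH (10 equiv), hydroquinidine anthraquinone-1,4-diyl diether ((DHQD)2AQN, 20 mol%), Et2O, −40 °C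
Reagents that add atoms: methanol (CO)
Why: Cinchona-alkaloid-catalysed alcoholysis (general-base desymmetrisation of a prochiral anhydride) distinguishes the enantiotopic carbonyls and so sets the future C4 stereocentre under catalyst control, the acid arm being the one that later becomes C4a and the ester arm the one that becomes C3/C2; the optical purity can be raised by crystallising an amine salt.

Step 2
Reactants: 2 (S)-5-methoxy-5-oxo-3-phenylpentanoic acid
Product: 3 methyl (3R)-5-chloro-5-oxo-3-phenylpentanoate
Conditions: (COCl)2, DMF (cat.), CH2Cl2, 0 °C → rt; concentrated cold, used at once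
Reagents that add atoms: oxalyl chloride (O=C(Cl)C(=O)Cl)
Why: Acyl chloride formation through the Vilsmeier-type chloroiminium leaves the non-enolisable β-stereocentre alone, and cold, prompt handling should prevent interchange of the ester and acyl chloride termini through a cyclic acyloxonium, which would erase the desymmetrisation.

Step 3
Reactants: 4 benzyl alcohol; 5 trichloroethylene
Product: 6 benzyl (E)-1,2-dichlorovinyl ether
Conditions: KH, THF, 0 °C; then 5, −50 °C → rt
Reagents that add atoms: none
Why: Addition–elimination of the potassium alkoxide on trichloroethylene (through dichloroacetylene formed by dehydrochlorination) is the standard entry to 1,2-dichlorovinyl ethers and should give mainly the E isomer, either isomer serving in step 4.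

Step 4
Reactants: 6 benzyl (E)-1,2-dichlorovinyl ether
Product: 9 benzyl ethynyl ether (benzyloxyacetylene), via chloroalkynyl ether 7 (not isolated), via lithium benzyloxyacetylide 8 (not isolated)
Conditions: n-BuLi (2.3 equiv), Et2O, −78 → −40 °C; then H2O, −78 → 0 °C; cold pentane extract, used at once
Reagents that add atoms: none
Why: Vinylic deprotonation with β-elimination gives the chloroalkyne, chlorine–lithium exchange gives the acetylide and cold protonation gives the ynol ether (dehydrohalogenation/halogen–metal exchange route to alkynyl ethers); the product is kept cold because benzyl alkynyl ethers rearrange sigmatropically on warming.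

Step 5
Reactants: 3 methyl (3R)-5-chloro-5-oxo-3-phenylpentanoate; 9 benzyl ethynyl ether
Product: 11 methyl (3R)-3-[2-(benzyloxy)-4-oxocyclobut-2-en-1-yl]-3-phenylpropanoate (both epimers at the ring carbon), via ketene 10 (not isolated)
Conditions: 9 (2 equiv), Et3N (1.3 equiv), CH2Cl2, slow addition of 3, 0 °C → rt
Reagents that add atoms: none
Why: Dehydrochlorination gives the monoalkylketene, which undergoes a thermal ketene–alkyne [2+2] cycloaddition in the orientation set by polarity (ketene carbonyl carbon to the unsubstituted alkyne carbon), placing the benzyloxy group on C3 and the side chain on C4 of the cyclobutenone; slow addition into excess alkyne limits ketene dimerisation, and the new ring stereocentre is uncontrolled but is destroyed in step 9.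

Step 6
Reactants: 12 3-(4-methoxyphenyl)propanal; 13 ethynylmagnesium bromide
Product: 14 rac-5-(4-methoxyphenyl)pent-1-yn-3-ol
Conditions: THF, 0 °C; then H2O (aqueous work-up)
Reagents that add atoms: none
Why: 1,2-Addition of an alkynyl Grignard reagent to an unhindered aldehyde gives the propargylic alcohol as a racemate, which is acceptable because this carbon becomes the ketone carbon in step 12.

Step 7
Reactants: 14 rac-5-(4-methoxyphenyl)pent-1-yn-3-ol
Product: 15 rac-tert-butyl{[5-(4-methoxyphenyl)pent-1-yn-3-yl]oxy}dimethylsilane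
Conditions: TBSCl, imidazole, DMF, rt
Reagents that add atoms: tert-butyldimethylsilyl chloride (CC(C)(C)[Si](C)(C)Cl)
Why: Standard imidazole-promoted silylation masks the hydroxyl against the strong bases of step 8 and the ketenes of step 9.

Step 8
Reactants: 15 rac-tert-butyl{[5-(4-methoxyphenyl)pent-1-yn-3-yl]oxy}dimethylsilane
Product: 18 rac-tert-butyl{[5-(4-methoxyphenyl)-1-[(triisopropylsilyl)oxy]pent-1-yn-3-yl]oxy}dimethylsilane, via lithium acetylide 16 (not isolated), via lithium ynolate 17 (not isolated)
Conditions: n-BuLi (1.05 equiv), THF, −78 °C; t-BuOOLi (from t-BuOOH, LiN(SiMe3)2), −78 → 0 °C; then i-Pr3SiOTf, −78 °C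
Reagents that add atoms: tert-butyl hydroperoxide (CC(C)(C)OO); triisopropylsilyl trifluoromethanesulfonate (CC(C)[Si](C(C)C)(C(C)C)OS(=O)(=O)C(F)(F)F)
Why: The lithium acetylide is oxidised at carbon by the lithium peroxide to the ynolate, which the bulky silyl triflate captures on oxygen (acetylide oxidation/ynolate O-silylation), the established three-step access to triisopropylsiloxyalkynes from an aldehyde without an ester homologation.

Step 9
Reactants: 11 methyl (3R)-3-[2-(benzyloxy)-4-oxocyclobut-2-en-1-yl]-3-phenylpropanoate; 18 the siloxyalkyne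
Product: 23 methyl (3S)-3-[6-(benzyloxy)-3-{1-[(tert-butyldimethylsilyl)oxy]-3-(4-methoxyphenyl)propyl}-2-hydroxy-4-[(triisopropylsilyl)oxy]phenyl]-3-phenylpropanoate, via vinylketene 19 (not isolated), via vinylcyclobutenone 20 (not isolated), via dienylketene 21 (not isolated), via cyclohexadienone 22 (not isolated)
Conditions: 18 (1.5 equiv), degassed toluene, 80 → 110 °C, sealed tube
Reagents that add atoms: none
Why: Heating opens 11 by 4π-electrocyclic cleavage of the C1–C4 bond to vinylketene 19, whose ketene carbon is attacked by the non-oxygenated carbon of 18 in a [2+2] cycloaddition to give 20; a second 4π opening gives dienylketene 21, which closes to dienone 22 and tautomerises to phenol 23. This is the Danheiser benzannulation of a cyclobutenone with a siloxyalkyne. Ring A is closed by a thermal 6π-electrocyclisation that joins the ketene carbon (C8a) to the alkene terminus (C4a). No stereocentre is created, since every ring carbon ends sp2, and the benzylic C4 centre takes part in no bond change and is carried through unchanged. The one selectivity required is the orientation of the ketene–alkyne addition, which the oxygen-induced polarisation of the ynol ether secures (carbinol-bearing carbon to C8a, oxygen-bearing carbon to C6), and this puts the free hydroxyl on C8a, the silyl ether on O7 and the benzyl ether on O5. Excess 18 keeps the new phenol from being acylated by 19, and release of two strained rings plus aromatisation drives the sequence.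

Step 10
Reactants: 23 the ring A phenol
Product: 24 (4S)-5-(benzyloxy)-8-{1-[(tert-butyldimethylsilyl)oxy]-3-(4-methoxyphenyl)propyl}-4-phenyl-7-[(triisopropylsilyl)oxy]chroman-2-one
Conditions: pyridinium p-toluenesulfonate (20 mol%), toluene, 4 Å MS, 80 °C
Reagents that add atoms: none
Why: Mild acid-catalysed lactonisation (intramolecular transesterification) is favoured by the crowding around C4a, can involve only the single free phenol on C8a and does not touch C4–H; any lactone already formed in step 9 is simply combined.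

Step 11
Reactants: 24 the silylated lactone
Product: 25 (4S)-5-(benzyloxy)-8-[1-hydroxy-3-(4-methoxyphenyl)propyl]-4-phenyl-7-[(triisopropylsilyl)oxy]chroman-2-one
Conditions: HF·pyridine, pyridine, THF, 0 °C → rt
Reagents that add atoms: none
Why: Under acidic fluoride an alkyl silyl ether is cleaved much faster than an aryl silyl ether (the reverse of basic fluoride), so the carbinol should be freed while the O7 silyl ether, lactone and benzyl ether remain, the pyridine buffer guarding against ionisation of the electron-rich benzylic position.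

Step 12
Reactants: 25 the benzylic alcohol
Product: 26 (4S)-5-(benzyloxy)-8-[3-(4-methoxyphenyl)propanoyl]-4-phenyl-7-[(triisopropylsilyl)oxy]chroman-2-one
Conditions: Dess–Martin periodinane, NaHCO3, CH2Cl2, 0 °C → rt
Reagents that add atoms: none
Why: Dess–Martin oxidation of a secondary benzylic alcohol under buffered conditions installs the aryl ketone, removes the carbinol stereocentre and leaves the silyl ether, benzyl ether and lactone alone.

Step 13
Reactants: 26 the silyl-protected ketone
Product: 27 (4S)-5-(benzyloxy)-7-hydroxy-8-[3-(4-methoxyphenyl)propanoyl]-4-phenylchroman-2-one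
Conditions: Bu4NF, AcOH (1:1), THF, 0 °C
Reagents that add atoms: none
Why: Fluoride cleavage of an aryl silyl ether, here activated by the ortho carbonyl, is fast at 0 °C, and the acetic acid buffer keeps the aryl lactone from being opened.

Step 14
Reactants: 27 the 5-O-benzyl ketone
Product: 28 (4S)-5,7-dihydroxy-8-[3-(4-methoxyphenyl)propanoyl]-4-phenylchroman-2-one (target)
Conditions: H2 (1 atm), 10% Pd/C, EtOAc, rt
Reagents that add atoms: none
Why: Hydrogenolysis of the aryl benzyl ether over palladium on carbon in a neutral solvent should spare the hydrogen-bonded aryl ketone, the lactone and the C4–H bond, which carries no leaving group, so C4 stays (S).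

Compound list
1 | 3-phenylglutaric anhydride | O=C1CC(c2ccccc2)CC(=O)O1 | starting material
2 | (S)-5-methoxy-5-oxo-3-phenylpentanoic acid | COC(=O)C[C@@H](c1ccccc1)CC(=O)O | intermediate
3 | methyl (3R)-5-chloro-5-oxo-3-phenylpentanoate | COC(=O)C[C@@H](c1ccccc1)CC(=O)Cl | intermediate
4 | benzyl alcohol | OCc1ccccc1 | starting material
5 | trichloroethylene | ClC=C(Cl)Cl | starting material
6 | benzyl (E)-1,2-dichlorovinyl ether | Cl/C=C(/Cl)OCc1ccccc1 | intermediate
7 | benzyl chloroethynyl ether | ClC#COCc1ccccc1 | intermediate (not isolated)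
8 | lithium benzyloxyacetylide | [Li]C#COCc1ccccc1 | intermediate (not isolated)
9 | benzyl ethynyl ether (benzyloxyacetylene) | C#COCc1ccccc1 | intermediate
10 | methyl (3R)-5-oxo-3-phenylpent-4-enoate (monoalkylketene) | COC(=O)C[C@@H](c1ccccc1)C=C=O | intermediate (not isolated)
11 | methyl (3R)-3-[2-(benzyloxy)-4-oxocyclobut-2-en-1-yl]-3-phenylpropanoate, both epimers at the ring carbon | COC(=O)C[C@@H](c1ccccc1)C1C(=O)C=C1OCc1ccccc1 | intermediate
12 | 3-(4-methoxyphenyl)propanal | COc1ccc(CCC=O)cc1 | starting material
13 | ethynylmagnesium bromide | C#C[Mg]Br | starting material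
14 | rac-5-(4-methoxyphenyl)pent-1-yn-3-ol | C#CC(O)CCc1ccc(OC)cc1 | intermediate
15 | rac-tert-butyl{[5-(4-methoxyphenyl)pent-1-yn-3-yl]oxy}dimethylsilane | C#CC(CCc1ccc(OC)cc1)O[Si](C)(C)C(C)(C)C | intermediate
16 | lithium 3-[(tert-butyldimethylsilyl)oxy]-5-(4-methoxyphenyl)pent-1-yn-1-ide (racemic) | [Li]C#CC(CCc1ccc(OC)cc1)O[Si](C)(C)C(C)(C)C | intermediate (not isolated)
17 | lithium 3-[(tert-butyldimethylsilyl)oxy]-5-(4-methoxyphenyl)pent-1-yn-1-olate (racemic) | [Li]OC#CC(CCc1ccc(OC)cc1)O[Si](C)(C)C(C)(C)C | intermediate (not isolated)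
18 | rac-tert-butyl{[5-(4-methoxyphenyl)-1-[(triisopropylsilyl)oxy]pent-1-yn-3-yl]oxy}dimethylsilane | CC(C)[Si](OC#CC(CCc1ccc(OC)cc1)O[Si](C)(C)C(C)(C)C)(C(C)C)C(C)C | intermediate
19 | methyl (3R)-5-(benzyloxy)-7-oxo-3-phenylhepta-4,6-dienoate (vinylketene, alkene geometry not fixed) | COC(=O)C[C@@H](c1ccccc1)C=C(OCc1ccccc1)C=C=O | intermediate (not isolated)
20 | methyl (3R)-5-(benzyloxy)-5-[3-{1-[(tert-butyldimethylsilyl)oxy]-3-(4-methoxyphenyl)propyl}-4-oxo-2-[(triisopropylsilyl)oxy]cyclobut-2-en-1-yl]-3-phenylpent-4-enoate (isomer mixture) | COC(=O)C[C@@H](c1ccccc1)C=C(OCc1ccccc1)C1C(=O)C(C(CCc2ccc(OC)cc2)O[Si](C)(C)C(C)(C)C)=C1O[Si](C(C)C)(C(C)C)C(C)C | intermediate (not isolated)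
21 | methyl (3R)-5-(benzyloxy)-8-{1-[(tert-butyldimethylsilyl)oxy]-3-(4-methoxyphenyl)propyl}-9-oxo-3-phenyl-7-[(triisopropylsilyl)oxy]nona-4,6,8-trienoate (dienylketene, C5 and C8 cis across C6=C7) | COC(=O)C[C@@H](c1ccccc1)C=C(OCc1ccccc1)/C=C(O[Si](C(C)C)(C(C)C)C(C)C)\C(=C=O)C(CCc1ccc(OC)cc1)O[Si](C)(C)C(C)(C)C | intermediate (not isolated)
22 | methyl (3R)-3-[2-(benzyloxy)-5-{1-[(tert-butyldimethylsilyl)oxy]-3-(4-methoxyphenyl)propyl}-6-oxo-4-[(triisopropylsilyl)oxy]cyclohexa-2,4-dien-1-yl]-3-phenylpropanoate (isomer mixture) | COC(=O)C[C@@H](c1ccccc1)C1C(=O)C(C(CCc2ccc(OC)cc2)O[Si](C)(C)C(C)(C)C)=C(O[Si](C(C)C)(C(C)C)C(C)C)C=C1OCc1ccccc1 | intermediate (not isolated)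
23 | methyl (3S)-3-[6-(benzyloxy)-3-{1-[(tert-butyldimethylsilyl)oxy]-3-(4-methoxyphenyl)propyl}-2-hydroxy-4-[(triisopropylsilyl)oxy]phenyl]-3-phenylpropanoate (both carbinol epimers) | COC(=O)C[C@@H](c1ccccc1)c1c(OCc2ccccc2)cc(O[Si](C(C)C)(C(C)C)C(C)C)c(C(CCc2ccc(OC)cc2)O[Si](C)(C)C(C)(C)C)c1O | intermediate
24 | (4S)-5-(benzyloxy)-8-{1-[(tert-butyldimethylsilyl)oxy]-3-(4-methoxyphenyl)propyl}-4-phenyl-7-[(triisopropylsilyl)oxy]chroman-2-one (both carbinol epimers) | O=C1C[C@@H](c2ccccc2)c2c(OCc3ccccc3)cc(O[Si](C(C)C)(C(C)C)C(C)C)c(C(CCc3ccc(OC)cc3)O[Si](C)(C)C(C)(C)C)c2O1 | intermediate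
25 | (4S)-5-(benzyloxy)-8-[1-hydroxy-3-(4-methoxyphenyl)propyl]-4-phenyl-7-[(triisopropylsilyl)oxy]chroman-2-one (both carbinol epimers) | O=C1C[C@@H](c2ccccc2)c2c(OCc3ccccc3)cc(O[Si](C(C)C)(C(C)C)C(C)C)c(C(O)CCc3ccc(OC)cc3)c2O1 | intermediate
26 | (4S)-5-(benzyloxy)-8-[3-(4-methoxyphenyl)propanoyl]-4-phenyl-7-[(triisopropylsilyl)oxy]chroman-2-one | O=C1C[C@@H](c2ccccc2)c2c(OCc3ccccc3)cc(O[Si](C(C)C)(C(C)C)C(C)C)c(C(=O)CCc3ccc(OC)cc3)c2O1 | intermediate
27 | (4S)-5-(benzyloxy)-7-hydroxy-8-[3-(4-methoxyphenyl)propanoyl]-4-phenylchroman-2-one | O=C1C[C@@H](c2ccccc2)c2c(OCc3ccccc3)cc(O)c(C(=O)CCc3ccc(OC)cc3)c2O1 | intermediate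
28 | (4S)-5,7-dihydroxy-8-[3-(4-methoxyphenyl)propanoyl]-4-phenylchroman-2-one | COc1ccc(CCC(=O)c2c(O)cc(O)c3c2OC(=O)C[C@H]3c2ccccc2)cc1 | target

Total step count: 14.
Longest linear sequence: 9 steps (steps 1, 2, 5, 9, 10, 11, 12, 13, 14); the branches that start at steps 3 and 6 are equally long.

Steps most likely to fail

Step 9. The cyclobutenone is a vinylogous ester and may open only at temperatures at which the silyl ynol ether isomerises by oxygen-to-carbon silyl shift, or the bulky ynol ether may add too slowly, so that the vinylketene is lost to dimerisation or to acylation of the product phenol. The fallback changes the ketenophile class to an alkyl ynol ether and adapts the end of the route; it sets out from aldehyde 12 and cyclobutenone 11 and returns at target 28. Lithium ethoxyacetylide (ethoxyacetylene, n-BuLi, THF, −78 °C) would be added to 12 to give rac-1-ethoxy-5-(4-methoxyphenyl)pent-1-yn-3-ol F1, which is silylated (TBSCl, imidazole) to the ynol ether F2. Heating F2 with 11 at 80–90 °C should give the 7-O-ethyl phenol F3 by the same cascade. Pyridinium p-toluenesulfonate would then close the lactone F4, buffered Bu4NF (no aryl silyl ether is present any more) would free the carbinol F5, and Dess–Martin oxidation would give the ketone F6. BCl3 in CH2Cl2 at −78 → 0 °C should finally cleave the ethyl ether ortho to the ketone (chelation-assisted) together with the benzyl ether, sparing the remote anisole, to give 28.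

Step 5. The monoalkylketene may dimerise faster than it is captured, and the benzyl alkynyl ether may rearrange or polymerise before it reacts. The fallback reaches vinylketene 19 without ynol ether or cyclobutenone, by 1,4-dehydrochlorination of a 3-benzyloxyalk-2-enoyl chloride; it sets out from acid chloride 3 and returns at intermediate 19 of step 9, and hence at 23. Acylation of the lithium enolate of allyl acetate with 3 (2 equiv of enolate, THF, −78 °C) would give the β-keto ester F7. O-Benzylation of its enol (BnOH, PPh3, diisopropyl azodicarboxylate) would give the enol ether F8, deallylation (Pd(PPh3)4, morpholine) the acid F9, and 1-chloro-N,N,2-trimethylprop-1-en-1-amine the acid chloride F10. With Et3N in the presence of 18 at room temperature, F10 should lose the γ-proton to give 19, which is captured as in step 9 and gives 23 on warming to 80 °C.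

Step 11. The acidic fluoride may fail to distinguish the two silyl ethers, or the electron-rich benzylic carbinol may ionise, leading to elimination to the styrene or to substitution. The fallback gives up the selectivity; it sets out from 24 and returns at 27. Bu4NF buffered with AcOH (excess, THF, 0 °C → rt) would remove both silyl groups to give the phenolic diol F11. MnO2 in CH2Cl2, which oxidises benzylic alcohols and tolerates the phenol, would then convert the carbinol into ketone 27 directly, so that step 13 is not needed.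

Further compounds
F1 | step 9 | rac-1-ethoxy-5-(4-methoxyphenyl)pent-1-yn-3-ol | CCOC#CC(O)CCc1ccc(OC)cc1
F2 | step 9 | rac-tert-butyl{[1-ethoxy-5-(4-methoxyphenyl)pent-1-yn-3-yl]oxy}dimethylsilane | CCOC#CC(CCc1ccc(OC)cc1)O[Si](C)(C)C(C)(C)C
F3 | step 9 | methyl (3S)-3-[6-(benzyloxy)-3-{1-[(tert-butyldimethylsilyl)oxy]-3-(4-methoxyphenyl)propyl}-4-ethoxy-2-hydroxyphenyl]-3-phenylpropanoate | COC(=O)C[C@@H](c1ccccc1)c1c(OCc2ccccc2)cc(OCC)c(C(CCc2ccc(OC)cc2)O[Si](C)(C)C(C)(C)C)c1O
F4 | step 9 | (4S)-5-(benzyloxy)-8-{1-[(tert-butyldimethylsilyl)oxy]-3-(4-methoxyphenyl)propyl}-7-ethoxy-4-phenylchroman-2-one | O=C1C[C@@H](c2ccccc2)c2c(OCc3ccccc3)cc(OCC)c(C(CCc3ccc(OC)cc3)O[Si](C)(C)C(C)(C)C)c2O1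
F5 | step 9 | (4S)-5-(benzyloxy)-7-ethoxy-8-[1-hydroxy-3-(4-methoxyphenyl)propyl]-4-phenylchroman-2-one | O=C1C[C@@H](c2ccccc2)c2c(OCc3ccccc3)cc(OCC)c(C(O)CCc3ccc(OC)cc3)c2O1
F6 | step 9 | (4S)-5-(benzyloxy)-7-ethoxy-8-[3-(4-methoxyphenyl)propanoyl]-4-phenylchroman-2-one | O=C1C[C@@H](c2ccccc2)c2c(OCc3ccccc3)cc(OCC)c(C(=O)CCc3ccc(OC)cc3)c2O1
F7 | step 5 | 1-allyl 7-methyl (5S)-3-oxo-5-phenylheptanedioate | COC(=O)C[C@@H](c1ccccc1)CC(=O)CC(=O)OCC=C
F8 | step 5 | 1-allyl 7-methyl (5S)-3-(benzyloxy)-5-phenylhept-2-enedioate | COC(=O)C[C@@H](c1ccccc1)CC(OCc1ccccc1)=CC(=O)OCC=C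
F9 | step 5 | (5S)-3-(benzyloxy)-7-methoxy-7-oxo-5-phenylhept-2-enoic acid | COC(=O)C[C@@H](c1ccccc1)CC(OCc1ccccc1)=CC(=O)O
F10 | step 5 | methyl (3S)-5-(benzyloxy)-7-chloro-7-oxo-3-phenylhept-5-enoate | COC(=O)C[C@@H](c1ccccc1)CC(OCc1ccccc1)=CC(=O)Cl
F11 | step 11 | (4S)-5-(benzyloxy)-7-hydroxy-8-[1-hydroxy-3-(4-methoxyphenyl)propyl]-4-phenylchroman-2-one | O=C1C[C@@H](c2ccccc2)c2c(OCc3ccccc3)cc(O)c(C(O)CCc3ccc(OC)cc3)c2O1
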